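## Retrosynthetic overview

1. The butenolide ring is closed last. The target comes from a cyclohexenylacetic acid tert-butyl ester that already carries the palmitate, by epoxidation of the ring alkene, epoxide-opening lactonization and dehydration in one flask.
2. That ester comes from a tetrasubstituted vinyl triflate and the zinc enolate of tert-butyl acetate (sp2–sp3 cross-coupling).
3. The vinyl triflate comes from the palmitate of (S)-4-hydroxyisophorone by conjugate reduction and O-triflation of the enolate.
4. (S)-4-Hydroxyisophorone comes from ketoisophorone by asymmetric transfer hydrogenation; this sets the carbinol centre (C6 of the target).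
5. Ring order: the carbocycle is bought with ketoisophorone; the only ring-forming event is the late lactone closure, which creates the quaternary C7a centre under control of the C6 ester.

Assumption: the sense of induction in step 1 follows the usual model for this catalyst class ((S,S)-ligand gives the (S)-allylic alcohol); it is checked on 2 by rotation or chiral GC, and the (R,R)-complex is used if it proves opposite.

## Route

Step 1
Reactants: 1 ketoisophorone (2,6,6-trimethylcyclohex-2-ene-1,4-dione)
Product: 2 (4S)-4-hydroxy-2,6,6-trimethylcyclohex-2-en-1-one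
Conditions: RuCl[(S,S)-TsDPEN](p-cymene) (0.5 mol %), KOH (1 mol %), i-PrOH, 25 °C
Reagents that add atoms: none
Why: Noyori–Ikariya asymmetric transfer hydrogenation reduces only the unhindered C4 carbonyl (C1 is flanked by the quaternary carbon), and in the six-membered bifunctional transition state the alkene takes the place of the aryl group of an aryl ketone, so the (S,S)-ligand delivers hydride to give the (S)-carbinol.

Step 2
Reactants: 2 (4S)-4-hydroxy-2,6,6-trimethylcyclohex-2-en-1-one; 3 palmitoyl chloride (hexadecanoyl chloride)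
Product: 4 (1S)-3,5,5-trimethyl-4-oxocyclohex-2-en-1-yl hexadecanoate
Conditions: pyridine (2 equiv), DMAP (5 mol %), CH2Cl2, 0 °C → rt
Reagents that add atoms: palmitoyl chloride (3), CCCCCCCCCCCCCCCC(=O)Cl
Why: DMAP-catalysed O-acylation (nucleophilic catalysis) of the secondary allylic alcohol goes with retention because the C–O bond is not touched.

Step 3
Reactants: 4 (1S)-3,5,5-trimethyl-4-oxocyclohex-2-en-1-yl hexadecanoate
Product: 6 (1R)-3,5,5-trimethyl-4-(trifluoromethanesulfonyloxy)cyclohex-3-en-1-yl hexadecanoate, via lithium enolate 5 (not isolated)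
Conditions: LiBH(s-Bu)3 (L-Selectride, 1.05 equiv), THF, −78 °C; then PhNTf2, −78 °C → rt; aq. NH4Cl
Reagents that add atoms: N-phenylbis(trifluoromethanesulfonimide) (PhNTf2), O=S(=O)(N(c1ccccc1)S(=O)(=O)C(F)(F)F)C(F)(F)F
Why: Conjugate (1,4) hydride reduction of the β-unsubstituted enone, whose carbonyl is shielded by the gem-dimethyl group, gives one regiodefined tetrasubstituted enolate that is O-triflated (reductive enol triflation); no stereocentre is made, and the carbinol descriptor changes from S to R only through the priority rules.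

Step 4
Reactants: 6 (1R)-3,5,5-trimethyl-4-(trifluoromethanesulfonyloxy)cyclohex-3-en-1-yl hexadecanoate; 7 tert-butyl bromoacetate
Product: 9 (1R)-4-(2-tert-butoxy-2-oxoethyl)-3,5,5-trimethylcyclohex-3-en-1-yl hexadecanoate, via Reformatsky reagent 8 (not isolated)
Conditions: 7, zinc dust (TMSCl-activated, 1.5 equiv), THF, 40 °C; then 6, Pd2(dba)3 (2.5 mol %), XPhos (10 mol %), THF, 50 °C
Reagents that add atoms: tert-butyl bromoacetate (7), CC(C)(C)OC(=O)CBr
Why: Negishi-type cross-coupling of a Reformatsky reagent (oxidative addition of the vinyl triflate to zerovalent palladium, transmetalation of the C-bound zinc enolate, reductive elimination) tolerates the palmitate and leaves the tetrasubstituted ring alkene and the carbinol centre unchanged.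

Step 5
Reactants: 9 (1R)-4-(2-tert-butoxy-2-oxoethyl)-3,5,5-trimethylcyclohex-3-en-1-yl hexadecanoate
Product: 13 (6S,7aR)-4,4,7a-trimethyl-2-oxo-2,4,5,6,7,7a-hexahydro-1-benzofuran-6-yl hexadecanoate, via syn-epoxide 10 (not isolated), via hydroxy lactone 11 (not isolated), via chlorosulfite 12 (not isolated)
Conditions: mCPBA (1.2 equiv), CH2Cl2, −20 → 0 °C; then CF3CO2H (2 equiv), 0 °C → rt; then pyridine (15 equiv), SOCl2 (5 equiv), 0 °C; one flask
Reagents that add atoms: none
Why: Prilezhaev epoxidation attacks the face anti to the pseudoaxial methyl of the gem-dimethyl group, which in the half-chair with an equatorial palmitate is the face cis to the ester (syn-epoxide 10, expected about 3–4:1, a reasoned estimate); acid then triggers anchimerically assisted trans-diaxial opening at the methyl-bearing epoxide carbon by the tert-butyl ester carbonyl from the face opposite the epoxide oxygen (inversion, loss of isobutene), which places the ring oxygen anti to the palmitate and sets C7a as R, and chlorosulfite elimination towards the only β-hydrogens (C3) gives the butenolide, the peracid oxygen leaving as SO2 so that every heavy atom of 13 comes from 9.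

## Compound list

1 | ketoisophorone (2,6,6-trimethylcyclohex-2-ene-1,4-dione) | CC1=CC(=O)CC(C)(C)C1=O | starting material
2 | (4S)-4-hydroxy-2,6,6-trimethylcyclohex-2-en-1-one | O[C@H]1CC(C)(C)C(=O)C(C)=C1 | intermediate
3 | palmitoyl chloride (hexadecanoyl chloride) | CCCCCCCCCCCCCCCC(=O)Cl | starting material
4 | (1S)-3,5,5-trimethyl-4-oxocyclohex-2-en-1-yl hexadecanoate | CCCCCCCCCCCCCCCC(=O)O[C@H]1CC(C)(C)C(=O)C(C)=C1 | intermediate
5 | lithium (4R)-4-(hexadecanoyloxy)-2,6,6-trimethylcyclohex-1-en-1-olate | CCCCCCCCCCCCCCCC(=O)O[C@H]1CC(C)(C)C([O-])=C(C)C1.[Li+] | intermediate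
6 | (1R)-3,5,5-trimethyl-4-(trifluoromethanesulfonyloxy)cyclohex-3-en-1-yl hexadecanoate | CCCCCCCCCCCCCCCC(=O)O[C@H]1CC(C)(C)C(OS(=O)(=O)C(F)(F)F)=C(C)C1 | intermediate
7 | tert-butyl bromoacetate | CC(C)(C)OC(=O)CBr | starting material
8 | (2-tert-butoxy-2-oxoethyl)zinc bromide | CC(C)(C)OC(=O)C[Zn]Br | intermediate
9 | (1R)-4-(2-tert-butoxy-2-oxoethyl)-3,5,5-trimethylcyclohex-3-en-1-yl hexadecanoate | CCCCCCCCCCCCCCCC(=O)O[C@H]1CC(C)(C)C(CC(=O)OC(C)(C)C)=C(C)C1 | intermediate
10 | tert-butyl 2-[(1R,4S,6S)-4-(hexadecanoyloxy)-2,2,6-trimethyl-7-oxabicyclo[4.1.0]heptan-1-yl]acetate (epoxide oxygen cis to the palmitoyloxy group) | CCCCCCCCCCCCCCCC(=O)O[C@H]1CC(C)(C)[C@@]2(CC(=O)OC(C)(C)C)O[C@@]2(C)C1 | intermediate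
11 | (3aR,6S,7aR)-3a-hydroxy-4,4,7a-trimethyl-2-oxooctahydro-1-benzofuran-6-yl hexadecanoate (cis-fused; ring oxygen anti and 3a-OH syn to the palmitoyloxy group) | CCCCCCCCCCCCCCCC(=O)O[C@H]1CC(C)(C)[C@]2(O)CC(=O)O[C@]2(C)C1 | intermediate
12 | (3aR,6S,7aR)-3a-(chlorosulfinyloxy)-4,4,7a-trimethyl-2-oxooctahydro-1-benzofuran-6-yl hexadecanoate | CCCCCCCCCCCCCCCC(=O)O[C@H]1CC(C)(C)[C@]2(OS(=O)Cl)CC(=O)O[C@]2(C)C1 | intermediate
13 | (−)-3-O-palmitoylloliolide, (6S,7aR)-4,4,7a-trimethyl-2-oxo-2,4,5,6,7,7a-hexahydro-1-benzofuran-6-yl hexadecanoate | CCCCCCCCCCCCCCCC(=O)O[C@H]1CC(C)(C)C2=CC(=O)O[C@]2(C)C1 | target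

## Step count and risks

Total step count: 5. Longest linear sequence: 5 (1 → 2 → 4 → 6 → 9 → 13).

The three steps most likely to fail are step 5, then step 4, then step 3.

Step 3 can give 1,2-reduction, or the hindered tetrasubstituted enolate can be triflated too slowly. The fallback sets out from 4 and comes back at 6. Conjugate reduction with catalytic [(Ph3P)CuH]6 and PhSiH3 in toluene gives, after work-up, the saturated ketone (1R)-3,5,5-trimethyl-4-oxocyclohexyl hexadecanoate F1 (mixture of methyl epimers, which does not matter). Electrophilic triflation of its only enolisable position with Tf2O and 2,6-di-tert-butyl-4-methylpyridine in CH2Cl2 then gives 6 without any anionic intermediate.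

Step 4 can stall because the triflate is tetrasubstituted and the C-bound zinc enolate transmetalates slowly. The fallback sets out from 4 and comes back at 9, replacing the cross-coupling by carbonyl addition. The same copper hydride reduction gives the ketone (1R)-3,5,5-trimethyl-4-oxocyclohexyl hexadecanoate F1. CeCl3-mediated addition of lithium tert-butyl acetate (LDA, tert-butyl acetate, THF, −78 °C) to the hindered ketone gives the β-hydroxy ester tert-butyl 2-[(4R)-4-(hexadecanoyloxy)-1-hydroxy-2,2,6-trimethylcyclohexyl]acetate F2 (diastereomer mixture, which does not matter). Dehydration with SOCl2 and pyridine, followed by DBU equilibration of any exocyclic isomer into the tetrasubstituted ring alkene, gives 9.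

Step 5 carries the most risk: the facial ratio of the irreversible epoxidation is only moderate, and the tetrasubstituted epoxide can rearrange under acid. The minor anti-epoxide would end as the C7a epimer of 13, to be removed by chromatography. The fallback sets out from 9 and comes back at 13, replacing the oxygen transfer by reversible iodonium formation. I2 and NaHCO3 in MeCN at 0 °C give the iodolactone (3aR,6S,7aR)-3a-iodo-4,4,7a-trimethyl-2-oxooctahydro-1-benzofuran-6-yl hexadecanoate F3, with the tert-butyl group lost as isobutene. Because the iodonium forms reversibly, the product should be funnelled through the trans-diaxial opening of the iodonium on the face cis to the ester, which gives the same relative configuration. DBU in toluene at rt then eliminates HI to give 13.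

## Further compounds

F1 | step 3 | (1R)-3,5,5-trimethyl-4-oxocyclohexyl hexadecanoate (mixture of C3 epimers) | CCCCCCCCCCCCCCCC(=O)O[C@H]1CC(C)(C)C(=O)C(C)C1
F2 | step 4 | tert-butyl 2-[(4R)-4-(hexadecanoyloxy)-1-hydroxy-2,2,6-trimethylcyclohexyl]acetate (mixture at C1 and C6) | CCCCCCCCCCCCCCCC(=O)O[C@H]1CC(C)(C)C(O)(CC(=O)OC(C)(C)C)C(C)C1
F3 | step 5 | (3aR,6S,7aR)-3a-iodo-4,4,7a-trimethyl-2-oxooctahydro-1-benzofuran-6-yl hexadecanoate | CCCCCCCCCCCCCCCC(=O)O[C@H]1CC(C)(C)[C@]2(I)CC(=O)O[C@]2(C)C1
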